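**Retrosynthetic overview**
1. The C6–OH comes from a C6–Br (lithiation, borylation, oxidation; last step). The side-chain bond between the allylic CH2 and the ring-bearing CH2 (C5''–C6'') is cut into allylic chloride 9 and Grignard reagent 16.
2. Key step: the bond from the cyclohexene CH to its CH2, and that ring stereocentre, come from a [2,3]-Wittig–Still rearrangement of stannylmethyl ether 12 (1,3-chirality transfer from the carbinol centre of 10).
3. The (E)-CH2Cl terminus of 9 comes from SeO2 oxidation of the prenyl end of chromene 6.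
4. The 2H-pyran ring comes from ring-closing metathesis of aryl linalyl ether 5, itself from SNAr of (S)-linalool on 5-bromo-2-fluorobenzaldehyde (the C2 stereocentre is bought and its C–O bond is never broken).
5. Ring order: the benzene and cyclohexene rings are bought intact; the pyran ring is the only ring made (step 3).

Assumption: (S)-(+)-linalool (1) and (R)-2,4,4-trimethylcyclohex-2-en-1-ol (10) are purchased as single enantiomers; 10 is not a routine catalogue compound, so its supply is the weak point of the plan.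

**Step 1**
Reactants: 1 (S)-(+)-linalool; 2 5-bromo-2-fluorobenzaldehyde
Product: 4 5-bromo-2-{[(3S)-3,7-dimethylocta-1,6-dien-3-yl]oxy}benzaldehyde, via potassium linaloolate 3 (not isolated)
Conditions: KH, THF, 0 °C; then 2, 18-crown-6 (cat.), 0 °C → rt
Reagents that add atoms: none
Why: SNAr – the fluoride ortho to CHO (para to Br) is displaced by the tertiary alkoxide oxygen, so the linalool C–O bond and its (S) centre are untouched.

**Step 2**
Reactants: 4 5-bromo-2-{[(3S)-3,7-dimethylocta-1,6-dien-3-yl]oxy}benzaldehyde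
Product: 5 4-bromo-1-{[(3S)-3,7-dimethylocta-1,6-dien-3-yl]oxy}-2-ethenylbenzene
Conditions: Ph3PCH3Br, KOtBu, THF, 0 °C → rt
Reagents that add atoms: methyltriphenylphosphonium bromide, C[P+](c1ccccc1)(c1ccccc1)c1ccccc1.[Br-]
Why: Wittig methylenation of the aryl aldehyde; the base-stable tertiary allyl aryl ether and the aryl bromide are not affected.

**Step 3**
Reactants: 5 4-bromo-1-{[(3S)-3,7-dimethylocta-1,6-dien-3-yl]oxy}-2-ethenylbenzene
Product: 6 (2S)-6-bromo-2-methyl-2-(4-methylpent-3-en-1-yl)-2H-chromene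
Conditions: Grubbs II (3 mol %), CH2Cl2 (0.01 M), 40 °C
Reagents that add atoms: none
Why: Ring-closing olefin metathesis of the two monosubstituted vinyl groups closes the pyran with loss of ethene, far faster than any reaction of the trisubstituted alkene; the quaternary centre is a spectator and the mild temperature avoids aromatic Claisen rearrangement.

**Step 4**
Reactants: 6 (2S)-6-bromo-2-methyl-2-(4-methylpent-3-en-1-yl)-2H-chromene
Product: 7 (2E)-5-[(2S)-6-bromo-2-methyl-2H-chromen-2-yl]-2-methylpent-2-en-1-ol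
Conditions: SeO2 (0.3 equiv), t-BuOOH (2 equiv), salicylic acid (0.1 equiv), CH2Cl2, 0 °C → rt
Reagents that add atoms: tert-butyl hydroperoxide, CC(C)(C)OO (terminal oxygen source, delivered through catalytic selenium dioxide, O=[Se]=O)
Why: Sharpless–Riley allylic oxidation (ene reaction, then [2,3]-sigmatropic shift of the allylseleninic acid) hydroxylates only the (E)-methyl of the prenyl terminus; the chromene has no allylic sp3 C–H.

**Step 5**
Reactants: 7 (2E)-5-[(2S)-6-bromo-2-methyl-2H-chromen-2-yl]-2-methylpent-2-en-1-ol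
Product: 9 (2S)-6-bromo-2-[(3E)-5-chloro-4-methylpent-3-en-1-yl]-2-methyl-2H-chromene, via allylic mesylate 8 (not isolated)
Conditions: MsCl, Et3N, CH2Cl2, −40 °C; then LiCl, THF, 0 °C → rt
Reagents that add atoms: lithium chloride, [Li+].[Cl-]
Why: Mesylation then SN2 displacement by chloride at the primary allylic carbon (Collington–Meyers type) proceeds without allylic transposition or E/Z loss.

**Step 6**
Reactants: 10 (R)-2,4,4-trimethylcyclohex-2-en-1-ol
Product: 12 tributyl({[(1R)-2,4,4-trimethylcyclohex-2-en-1-yl]oxy}methyl)stannane, via potassium cyclohexenolate 11 (not isolated)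
Conditions: KH, THF, 0 °C; then Bu3SnCH2I, rt
Reagents that add atoms: (iodomethyl)tributylstannane, CCCC[Sn](CCCC)(CCCC)CI
Why: Williamson etherification of the potassium alkoxide with Still's reagent; the carbinol C–O bond is not touched.

**Step 7**
Reactants: 12 tributyl({[(1R)-2,4,4-trimethylcyclohex-2-en-1-yl]oxy}methyl)stannane
Product: 14 [(1S)-2,6,6-trimethylcyclohex-2-en-1-yl]methanol ((S)-α-cyclogeraniol), via lithiomethyl ether 13 (not isolated)
Conditions: n-BuLi, THF, −78 → 0 °C; then H2O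
Reagents that add atoms: none
Why: Tin–lithium exchange then [2,3]-Wittig–Still sigmatropic rearrangement: the CH2 carbanion bonds to C3 on the face of the breaking C1–O bond (suprafacial), so the (R) carbinol centre is converted into the (S) ring centre.

**Step 8**
Reactants: 14 [(1S)-2,6,6-trimethylcyclohex-2-en-1-yl]methanol
Product: 15 (6S)-6-(bromomethyl)-1,5,5-trimethylcyclohex-1-ene
Conditions: CBr4, PPh3, CH2Cl2, 0 °C → rt
Reagents that add atoms: carbon tetrabromide, BrC(Br)(Br)Br
Why: Appel bromination (SN2 at the primary carbon) under neutral conditions; the adjacent ring stereocentre is not involved.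

**Step 9**
Reactants: 15 (6S)-6-(bromomethyl)-1,5,5-trimethylcyclohex-1-ene; 9 (2S)-6-bromo-2-[(3E)-5-chloro-4-methylpent-3-en-1-yl]-2-methyl-2H-chromene
Product: 17 (2S)-6-bromo-2-methyl-2-{(3E)-4-methyl-6-[(1S)-2,6,6-trimethylcyclohex-2-en-1-yl]hex-3-en-1-yl}-2H-chromene, via Grignard reagent 16 (not isolated)
Conditions: 15, Mg, THF, rt; then 9, Li2CuCl4 (5 mol %), THF, −78 → 0 °C
Reagents that add atoms: none
Why: Kochi–Schlosser copper-catalysed sp3–sp3 coupling: the primary Grignard attacks the primary allylic chloride at the α-carbon with retention of the E-alkene, and the aryl bromide is inert at this temperature.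

**Step 10**
Reactants: 17 (2S)-6-bromo-2-methyl-2-{(3E)-4-methyl-6-[(1S)-2,6,6-trimethylcyclohex-2-en-1-yl]hex-3-en-1-yl}-2H-chromene
Product: 20 (2S)-2-methyl-2-{(3E)-4-methyl-6-[(1S)-2,6,6-trimethylcyclohex-2-en-1-yl]hex-3-en-1-yl}-2H-chromen-6-ol, via aryllithium 18 (not isolated), via lithium aryltrimethoxyborate 19 (not isolated)
Conditions: n-BuLi, THF, −78 °C; B(OMe)3, −78 °C → rt; then 30 % H2O2, aq NaOH, 0 °C
Reagents that add atoms: hydrogen peroxide, OO
Why: Bromine–lithium exchange, borylation and boronate oxidation (1,2-aryl shift from B to O) turn C–Br into C–OH at low temperature; alkenes and both stereocentres are untouched.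

**Compound list**
1 | (S)-(+)-linalool, (3S)-3,7-dimethylocta-1,6-dien-3-ol | C=C[C@@](C)(O)CCC=C(C)C | starting material
2 | 5-bromo-2-fluorobenzaldehyde | O=Cc1cc(Br)ccc1F | starting material
3 | potassium (3S)-3,7-dimethylocta-1,6-dien-3-olate | C=C[C@@](C)([O-])CCC=C(C)C.[K+] | intermediate
4 | 5-bromo-2-{[(3S)-3,7-dimethylocta-1,6-dien-3-yl]oxy}benzaldehyde | C=C[C@@](C)(Oc1ccc(Br)cc1C=O)CCC=C(C)C | intermediate
5 | 4-bromo-1-{[(3S)-3,7-dimethylocta-1,6-dien-3-yl]oxy}-2-ethenylbenzene | C=C[C@@](C)(Oc1ccc(Br)cc1C=C)CCC=C(C)C | intermediate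
6 | (2S)-6-bromo-2-methyl-2-(4-methylpent-3-en-1-yl)-2H-chromene | CC(C)=CCC[C@@]1(C)C=Cc2cc(Br)ccc2O1 | intermediate
7 | (2E)-5-[(2S)-6-bromo-2-methyl-2H-chromen-2-yl]-2-methylpent-2-en-1-ol | OC/C(C)=C/CC[C@@]1(C)C=Cc2cc(Br)ccc2O1 | intermediate
8 | (2E)-5-[(2S)-6-bromo-2-methyl-2H-chromen-2-yl]-2-methylpent-2-en-1-yl methanesulfonate | CS(=O)(=O)OC/C(C)=C/CC[C@@]1(C)C=Cc2cc(Br)ccc2O1 | intermediate
9 | (2S)-6-bromo-2-[(3E)-5-chloro-4-methylpent-3-en-1-yl]-2-methyl-2H-chromene | ClC/C(C)=C/CC[C@@]1(C)C=Cc2cc(Br)ccc2O1 | intermediate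
10 | (R)-2,4,4-trimethylcyclohex-2-en-1-ol | O[C@@H]1CCC(C)(C)C=C1C | starting material
11 | potassium (1R)-2,4,4-trimethylcyclohex-2-en-1-olate | [O-][C@@H]1CCC(C)(C)C=C1C.[K+] | intermediate
12 | tributyl({[(1R)-2,4,4-trimethylcyclohex-2-en-1-yl]oxy}methyl)stannane | CCCC[Sn](CCCC)(CCCC)CO[C@@H]1CCC(C)(C)C=C1C | intermediate
13 | ({[(1R)-2,4,4-trimethylcyclohex-2-en-1-yl]oxy}methyl)lithium | [Li]CO[C@@H]1CCC(C)(C)C=C1C | intermediate
14 | [(1S)-2,6,6-trimethylcyclohex-2-en-1-yl]methanol | CC1=CCCC(C)(C)[C@@H]1CO | intermediate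
15 | (6S)-6-(bromomethyl)-1,5,5-trimethylcyclohex-1-ene | CC1=CCCC(C)(C)[C@@H]1CBr | intermediate
16 | {[(1S)-2,6,6-trimethylcyclohex-2-en-1-yl]methyl}magnesium bromide | CC1=CCCC(C)(C)[C@@H]1C[Mg]Br | intermediate
17 | (2S)-6-bromo-2-methyl-2-{(3E)-4-methyl-6-[(1S)-2,6,6-trimethylcyclohex-2-en-1-yl]hex-3-en-1-yl}-2H-chromene | CC1=CCCC(C)(C)[C@@H]1CC/C(C)=C/CC[C@@]1(C)C=Cc2cc(Br)ccc2O1 | intermediate
18 | the 6-lithio analogue of 17 (aryllithium) | CC1=CCCC(C)(C)[C@@H]1CC/C(C)=C/CC[C@@]1(C)C=Cc2cc([Li])ccc2O1 | intermediate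
19 | lithium trimethoxy(chromen-6-yl)borate of the same skeleton | CC1=CCCC(C)(C)[C@@H]1CC/C(C)=C/CC[C@@]1(C)C=Cc2cc(ccc2O1)[B-](OC)(OC)OC.[Li+] | intermediate
20 | (2S)-2-methyl-2-{(3E)-4-methyl-6-[(1S)-2,6,6-trimethylcyclohex-2-en-1-yl]hex-3-en-1-yl}-2H-chromen-6-ol | CC1=CCCC(C)(C)[C@@H]1CC/C(C)=C/CC[C@@]1(C)C=Cc2cc(O)ccc2O1 | target

**Step count and risks**
Total steps: 10. Longest linear sequence: 7 (steps 1, 2, 3, 4, 5, 9, 10); the ring branch is steps 6, 7, 8 and joins at step 9.

The three steps most likely to fail are steps 1, 7 and 9.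

Step 1 (SNAr of a hindered tertiary alkoxide next to a free aldehyde; alkoxide attack on CHO and Tishchenko-type side reactions may compete). The fallback sets out from 1 (as its alkoxide 3) and comes back at 4. The ether is made on a nitrile instead of the aldehyde: 3 and 5-bromo-2-fluorobenzonitrile (THF, 0 °C → rt) give 5-bromo-2-{[(3S)-3,7-dimethylocta-1,6-dien-3-yl]oxy}benzonitrile F1. DIBAL-H (toluene, −78 °C) followed by aqueous acid then converts the nitrile into aldehyde 4.

Step 7 ([2,3]-shift onto a carbon flanked by a quaternary centre; [1,2]-shift or simple protonation of 13 may compete). The fallback sets out from 10 and comes back at 14, replacing the rearrangement by a carbamate-directed syn-SN2′ cuprate substitution. Alcohol 10 and phenyl isocyanate give (1R)-2,4,4-trimethylcyclohex-2-en-1-yl N-phenylcarbamate F2. Deprotonation (n-BuLi), CuI and (isopropoxydimethylsilyl)methylmagnesium chloride deliver the silylmethyl group to C3 on the face of the carbamate, giving isopropoxydimethyl{[(1S)-2,6,6-trimethylcyclohex-2-en-1-yl]methyl}silane F3. Tamao oxidation (H2O2, KF, KHCO3, THF/MeOH) gives 14.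

Step 9 (formation of a β-branched homoallylic Grignard reagent and α- versus γ-selectivity in the copper-catalysed coupling). The fallback sets out from 15 (with 9) and comes back at 17, joining the fragments through a sulfone-stabilised carbanion. Bromide 15 and sodium benzenesulfinate (DMF, NaI cat., 80 °C) give ({[(1S)-2,6,6-trimethylcyclohex-2-en-1-yl]methyl}sulfonyl)benzene F4. Its lithio derivative (n-BuLi, THF, −78 °C) is alkylated by chloride 9 to give (2S)-6-bromo-2-methyl-2-{(3E)-4-methyl-6-(phenylsulfonyl)-6-[(1S)-2,6,6-trimethylcyclohex-2-en-1-yl]hex-3-en-1-yl}-2H-chromene F5 (both epimers at the sulfonyl carbon). Buffered 6 % Na(Hg) (Na2HPO4, MeOH/THF, −20 °C) removes the sulfonyl group to give 17; survival of the aryl bromide under these conditions has to be checked.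

**Further compounds**
F1 | step 1 | 5-bromo-2-{[(3S)-3,7-dimethylocta-1,6-dien-3-yl]oxy}benzonitrile | C=C[C@@](C)(Oc1ccc(Br)cc1C#N)CCC=C(C)C
F2 | step 7 | (1R)-2,4,4-trimethylcyclohex-2-en-1-yl N-phenylcarbamate | O=C(Nc1ccccc1)O[C@@H]1CCC(C)(C)C=C1C
F3 | step 7 | isopropoxydimethyl{[(1S)-2,6,6-trimethylcyclohex-2-en-1-yl]methyl}silane | CC1=CCCC(C)(C)[C@@H]1C[Si](C)(C)OC(C)C
F4 | step 9 | ({[(1S)-2,6,6-trimethylcyclohex-2-en-1-yl]methyl}sulfonyl)benzene | CC1=CCCC(C)(C)[C@@H]1CS(=O)(=O)c1ccccc1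
F5 | step 9 | (2S)-6-bromo-2-methyl-2-{(3E)-4-methyl-6-(phenylsulfonyl)-6-[(1S)-2,6,6-trimethylcyclohex-2-en-1-yl]hex-3-en-1-yl}-2H-chromene | CC1=CCCC(C)(C)[C@@H]1C(C/C(C)=C/CC[C@@]2(C)C=Cc3cc(Br)ccc3O2)S(=O)(=O)c1ccccc1
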